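**Assumption:** the target has no stereocentre (planar, achiral flavone), so there is no enantiomer to control. Compound numbers follow the forward steps; the overview uses names only.

## Retrosynthetic overview

1. Target ⇒ open-chain tetrabromo 2-methoxy-1,3-diaryl-1,3-diketone. Four aryl C–O bonds are made in one operation from C–Br bonds: O1–C8a (ring closure), C5–OH, C7–OH and C4'–OH.
2. Diketone ⇒ 2,4,6-tribromo-3,5-dimethoxybenzoyl chloride + 1-(4-bromo-2,5-dimethoxyphenyl)-2-methoxyethanone (C3–C4 bond, C-acylation).
3. Acid chloride ⇒ 3,5-dimethoxybenzoic acid + Br2. Ketone ⇒ 1,4-dibromo-2,5-dimethoxybenzene + the Weinreb amide of methoxyacetic acid.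
4. Ring order: rings A and B are bought as benzenes; ring C (the 4-pyranone) is the only ring built and is closed last. Ring A is symmetric, so either ortho bromide closes to the same product.
5. All five OMe groups come from the starting materials and all three OH groups arise in the last step, so no protecting groups are used.

## Route

**Step 1**
Reactants: 1 3,5-dimethoxybenzoic acid
Product: 2 2,4,6-tribromo-3,5-dimethoxybenzoic acid
Conditions: Br2 (4 equiv), AcOH, rt then 70 °C; aq. NaHSO3
Reagents that add atoms: bromine, BrBr
Why: Electrophilic aromatic bromination: C2, C4 and C6 are each ortho or para to both OMe groups while the carboxyl-bearing C1 is meta to both, so three brominations fill the activated positions without ipso bromodecarboxylation (compare the 2,4,6-tribromination of 3-hydroxybenzoic acid).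

**Step 2**
Reactants: 3 1,4-dibromo-2,5-dimethoxybenzene; 4 N,2-dimethoxy-N-methylacetamide
Product: 6 1-(4-bromo-2,5-dimethoxyphenyl)-2-methoxyethan-1-one, via aryllithium 5 (not isolated)
Conditions: n-BuLi (1.0 equiv), THF, −78 °C, 30 min; then 4 (1.2 equiv), −78 → 0 °C; 1 M HCl
Reagents that add atoms: none
Why: Bromine–lithium exchange on the symmetric dibromide stops after one exchange at −78 °C (the ortho-OMe-stabilised aryllithium has no ortho bromine and cannot form an aryne), and acylation by the Weinreb amide stops at the ketone (Weinreb ketone synthesis).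

**Step 3**
Reactants: 2 2,4,6-tribromo-3,5-dimethoxybenzoic acid; 6 1-(4-bromo-2,5-dimethoxyphenyl)-2-methoxyethan-1-one
Product: 8 1-(4-bromo-2,5-dimethoxyphenyl)-2-methoxy-3-(2,4,6-tribromo-3,5-dimethoxyphenyl)propane-1,3-dione, via acid chloride 7 (not isolated)
Conditions: (COCl)2 (1.5 equiv), DMF (cat.), CH2Cl2, 0 °C → rt, evaporate; then 6 (1.0 equiv), MgBr2·OEt2 (2.5 equiv), i-Pr2NEt (3 equiv), CH2Cl2, 0 °C → rt; 1 M HCl
Reagents that add atoms: oxalyl chloride, ClC(=O)C(=O)Cl (gives the Cl of 7 only; none of its atoms stays in 8)
Why: The acid chloride acylates at carbon the magnesium-chelated enolate of 6 formed by soft enolisation (crossed Claisen-type C-acylation to a 1,3-diketone), 2,6-dihalobenzoyl chlorides being reactive enough towards carbon nucleophiles as in quinolone syntheses; the new C2 centre is racemic and enolisable and becomes sp2 in step 4, so no stereocontrol is needed.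

**Step 4**
Reactants: 8 1-(4-bromo-2,5-dimethoxyphenyl)-2-methoxy-3-(2,4,6-tribromo-3,5-dimethoxyphenyl)propane-1,3-dione
Product: 10 5,7-dihydroxy-2-(4-hydroxy-2,5-dimethoxyphenyl)-3,6,8-trimethoxy-4H-chromen-4-one (the target), via tribromoflavone 9 (not isolated)
Conditions: CuI (20 mol %), N,N'-bis(4-hydroxy-2,6-dimethylphenyl)oxalamide (20 mol %), Cs2CO3 (1.5 equiv), degassed DMSO (0.05 M), 80 °C, Ar; then LiOH·H2O (12 equiv), H2O (DMSO/H2O 4:1), 100 °C; 2 M HCl, 50 °C
Reagents that add atoms: lithium hydroxide monohydrate, [Li+].[OH-].O (hydroxide supplies the three phenolic O atoms)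
Why: Proposed new method: a staged one-pot Cu(I)/oxalamide domino in which the caesium enolate of 8 first closes ring C by intramolecular Ullmann-type O-arylation at either of the two equivalent ortho C–Br bonds of the symmetric A ring (six-membered ring, O1–C8a bond, gives 9); this closure switches on the rest, because it turns the twisted aryl ketone into a planar chromone in which the remaining A-ring bromides sit peri/ortho (C5, carbonyl-chelating for Cu) and para (C7) to the C4 carbonyl and the B-ring bromide sits para to the vinylogous C2, while the A-ring OMe groups are meta and stay inert; LiOH/water then lets the same catalyst convert all three C–Br bonds into C–OH (oxidative addition, Br/OH exchange on Cu, C–O reductive elimination); the di-ortho-substituted phenoxides are too crowded to form diaryl ethers, hydroxide addition at C2 only gives ring-opened enolate material that resists retro-Claisen cleavage and recloses on acid work-up, and a Wessely–Moser shift is degenerate because ring A is symmetric; closest known reaction types are the Cu-catalysed cyclisation of 1-(2-haloaryl)-1,3-diketones to flavones and the Cu/oxalamide hydroxylation of aryl bromides with LiOH, which have not been combined in one pot or shown on a tetrabromide with di-ortho-substituted C–Br bonds.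

## Compound list

1 | 3,5-dimethoxybenzoic acid | COc1cc(OC)cc(C(=O)O)c1 | starting material
2 | 2,4,6-tribromo-3,5-dimethoxybenzoic acid | OC(=O)c1c(Br)c(OC)c(Br)c(OC)c1Br | intermediate
3 | 1,4-dibromo-2,5-dimethoxybenzene | COc1cc(Br)c(OC)cc1Br | starting material
4 | N,2-dimethoxy-N-methylacetamide | COCC(=O)N(C)OC | starting material
5 | (4-bromo-2,5-dimethoxyphenyl)lithium | [Li]c1cc(OC)c(Br)cc1OC | intermediate (not isolated)
6 | 1-(4-bromo-2,5-dimethoxyphenyl)-2-methoxyethan-1-one | COCC(=O)c1cc(OC)c(Br)cc1OC | intermediate
7 | 2,4,6-tribromo-3,5-dimethoxybenzoyl chloride | ClC(=O)c1c(Br)c(OC)c(Br)c(OC)c1Br | intermediate (not isolated)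
8 | 1-(4-bromo-2,5-dimethoxyphenyl)-2-methoxy-3-(2,4,6-tribromo-3,5-dimethoxyphenyl)propane-1,3-dione (racemic at C2, enolisable) | COC(C(=O)c1cc(OC)c(Br)cc1OC)C(=O)c1c(Br)c(OC)c(Br)c(OC)c1Br | intermediate
9 | 5,7-dibromo-2-(4-bromo-2,5-dimethoxyphenyl)-3,6,8-trimethoxy-4H-chromen-4-one | COc1cc(-c2oc3c(OC)c(Br)c(OC)c(Br)c3c(=O)c2OC)c(OC)cc1Br | intermediate (not isolated)
10 | 5,7,4'-trihydroxy-3,6,8,2',5'-pentamethoxyflavone (achiral) | COc1cc(-c2oc3c(OC)c(O)c(OC)c(O)c3c(=O)c2OC)c(OC)cc1O | target

## Step count

Total: 4 steps (steps 2, 3 and 4 each pass through one non-isolated intermediate).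
Longest linear sequence: 3 steps (1 → 2 → 8 → 10, or 3 → 6 → 8 → 10).

## Three steps most likely to fail, with fallbacks

**Step 4 (the proposed new domino).** Risks: incomplete hydroxylation at C7 (flanked by two OMe groups), protodebromination, or base damage to the diketone/flavone. The fallback sets out from 8 and comes back at 10 using known chemistry and no hydroxide. Compound 8 is cyclised alone by the known Cu-catalysed intramolecular O-arylation of o-bromoaryl 1,3-diketones (CuI, K2CO3, DMF, 100 °C) and 9 is isolated. The three C–Br bonds of 9 are then coupled with benzyl alcohol by Pd-catalysed C–O cross-coupling (tBuBrettPhos Pd G3, Cs2CO3, toluene, 90 °C) to give 5,7-bis(benzyloxy)-2-[4-(benzyloxy)-2,5-dimethoxyphenyl]-3,6,8-trimethoxy-4H-chromen-4-one F5. Hydrogenolysis (H2, Pd/C, EtOAc/MeOH) then gives 10.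

**Step 3 (C-acylation with a di-ortho-bromo acid chloride).** Risks: O-acylation to the enol ester, or no reaction for steric reasons. The fallback sets out from 7 (made from 2 as in step 3) and from 6, and comes back at 8. It replaces acyl substitution by addition to an aldehyde, which tolerates ortho crowding far better. Acid chloride 7 is reduced with LiAlH(Ot-Bu)3 (THF, −78 °C) to 2,4,6-tribromo-3,5-dimethoxybenzaldehyde F2. Ketone 6 is deprotonated with LDA (THF, −78 °C) to the lithium (Z)-enolate of 6 F3. This adds to F2 to give the aldol 1-(4-bromo-2,5-dimethoxyphenyl)-3-hydroxy-2-methoxy-3-(2,4,6-tribromo-3,5-dimethoxyphenyl)propan-1-one F4 (racemic mixture of diastereomers; both centres are lost later). Dess–Martin oxidation of F4 gives 8.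

**Step 1 (exhaustive bromination).** Risks: the third bromination at C4 (between two OMe groups, para to CO2H) may stall at the 2,6-dibromide, or HBr may cleave a methyl ether on heating. The fallback does not set out from a numbered compound of the route. It replaces 1 with commercial 4-bromo-3,5-dimethoxybenzoic acid F1, which already carries the difficult C4–Br bond. Its two free positions are each ortho and para to a methoxy group and take bromine at room temperature (Br2 2.2 equiv, AcOH). The route is rejoined at 2.

## Further compounds

F1 | step 1 | 4-bromo-3,5-dimethoxybenzoic acid | COc1cc(C(=O)O)cc(OC)c1Br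
F2 | step 3 | 2,4,6-tribromo-3,5-dimethoxybenzaldehyde | O=Cc1c(Br)c(OC)c(Br)c(OC)c1Br
F3 | step 3 | lithium (Z)-enolate of 6 | [Li]O/C(=C\OC)c1cc(OC)c(Br)cc1OC
F4 | step 3 | 1-(4-bromo-2,5-dimethoxyphenyl)-3-hydroxy-2-methoxy-3-(2,4,6-tribromo-3,5-dimethoxyphenyl)propan-1-one (racemic, mixture of diastereomers) | COC(C(O)c1c(Br)c(OC)c(Br)c(OC)c1Br)C(=O)c1cc(OC)c(Br)cc1OC
F5 | step 4 | 5,7-bis(benzyloxy)-2-[4-(benzyloxy)-2,5-dimethoxyphenyl]-3,6,8-trimethoxy-4H-chromen-4-one | COc1cc(-c2oc3c(OC)c(OCc4ccccc4)c(OC)c(OCc4ccccc4)c3c(=O)c2OC)c(OC)cc1OCc1ccccc1
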